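**Plan**
- The target is a 2,4,6-trihydroxyphenyl ketone on a C20 chain (ketone carbon = C1) with a free C17 carbinol and Z-alkenes at C5=C6, C8=C9, C11=C12 and C14=C15, each pair separated by one CH2 (C7, C10, C13). Every CH=CH is therefore read as C≡C, and the C8/C9 pair, two CH carbons flanked by CH2-7 and CH2-10, as acetylene.
- Retrosynthetic cuts, in order: the three aryl O–CH2OMe acetals; fourfold cis-hydrogenation (tetraene from tetrayne); C7–C8 and C9–C10 (acetylene as a two-carbon linchpin between two propargylic bromides); then C13–C14 and C15–C16 on the left, aryl–C1 and C6–C7 on the right.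
- Forward: epoxide opening gives the C14–C20 alkynol, which is extended to the C10–C20 diynyl bromide. Hex-5-ynoic acid gives the C1–C7 aryl ketone bromide. One flask joins both bromides through silyl-masked acetylene to the complete C20 tetrayne; Lindlar reduction and MOM removal finish. No ring is formed; the benzene ring is bought as phloroglucinol.
- Stereochemistry: C17 (R) comes from (R)-2-propyloxirane and is never touched. The four Z-alkenes come from syn addition of H2 to the four alkynes in a single step.
- The only protecting groups are three MOM ethers on the phenols; the C17 hydroxyl stays free throughout.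

Key step: step 9

Assumption: (R)-2-propyloxirane is taken as a commercial, enantiopure building block (it is also the product of hydrolytic kinetic resolution of the racemate).

**Route**

Step 1
Reactants: 1 (R)-2-propyloxirane
Product: 2 (R)-hept-1-yn-4-ol
Conditions: LiC≡CH·H2NCH2CH2NH2, DMSO, 0 °C → rt; then H2O
Reagents that add atoms: lithium acetylide–ethylenediamine complex, [Li]C#C.NCCN
Why: Epoxide alkynylation: the acetylide opens the terminal epoxide by SN2 at the unsubstituted CH2, so the C–O bond at the stereocentre is untouched and the (R) configuration of 1 becomes C17 (R) of the target.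

Step 2
Reactants: 2 (R)-hept-1-yn-4-ol; 3 4-chlorobut-2-yn-1-ol
Product: 4 (8R)-undeca-2,5-diyne-1,8-diol
Conditions: CuI, NaI, Cs2CO3, DMF, rt, Ar
Reagents that add atoms: none
Why: Copper(I)-mediated coupling of a terminal alkyne with a propargylic chloride under carbonate/iodide conditions (skipped-diyne synthesis), which tolerates both free hydroxyls and leaves C17 untouched.

Step 3
Reactants: 4 (8R)-undeca-2,5-diyne-1,8-diol
Product: 5 (4R)-11-bromoundeca-6,9-diyn-4-ol
Conditions: CBr4 (1.05 equiv), PPh3 (1.1 equiv), CH2Cl2, −40 → −10 °C
Reagents that add atoms: carbon tetrabromide, BrC(Br)(Br)Br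
Why: Appel bromination: with about one equivalent of reagent at low temperature the unhindered primary propargylic alcohol should be activated and displaced much faster than the secondary carbinol, so the C17 hydroxyl and its configuration are kept.

Step 4
Reactants: 6 phloroglucinol
Product: 7 1,3,5-tris(methoxymethoxy)benzene
Conditions: MOMCl, i-Pr2NEt, CH2Cl2/DMF, 0 °C → rt
Reagents that add atoms: chloromethyl methyl ether, COCCl
Why: Threefold O-alkylation of the phenols to the MOM acetals (acetal protection); the amine base favours O- over C-alkylation.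

Step 5
Reactants: 8 hex-5-ynoic acid
Product: 9 7-hydroxyhept-5-ynoic acid
Conditions: n-BuLi (2.1 equiv), THF, −78 → −20 °C; (CH2O)n, −20 °C → rt; then 1 M HCl
Reagents that add atoms: paraformaldehyde (as formaldehyde), C=O
Why: Alkyne hydroxymethylation: the carboxylate/acetylide dianion adds through the alkynyl carbon to formaldehyde, while the carboxylate is inert to the acetylide.

Step 6
Reactants: 9 7-hydroxyhept-5-ynoic acid
Product: 10 7-hydroxy-N-methoxy-N-methylhept-5-ynamide
Conditions: MeNH(OMe)·HCl, EDC·HCl, HOBt, N-methylmorpholine, CH2Cl2, 0 °C → rt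
Reagents that add atoms: N,O-dimethylhydroxylamine hydrochloride, CNOC.Cl
Why: Carbodiimide/HOBt amide coupling to the Weinreb amide; the amine should outcompete the primary alcohol for the active ester.

Step 7
Reactants: 7 1,3,5-tris(methoxymethoxy)benzene; 10 7-hydroxy-N-methoxy-N-methylhept-5-ynamide
Product: 12 7-hydroxy-1-[2,4,6-tris(methoxymethoxy)phenyl]hept-5-yn-1-one, via aryllithium 11 (not isolated)
Conditions: 7 (2.4 equiv), n-BuLi (2.3 equiv), THF, 0 °C; then 10, −78 → 0 °C; then H2O
Reagents that add atoms: none
Why: Directed ortho-lithiation of 7 between two OMOM groups, then Weinreb ketone synthesis through a chelated tetrahedral intermediate that prevents over-addition; one extra equivalent of 11 is spent on the hydroxyl, which travels as its lithium alkoxide.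

Step 8
Reactants: 12 7-hydroxy-1-[2,4,6-tris(methoxymethoxy)phenyl]hept-5-yn-1-one
Product: 13 7-bromo-1-[2,4,6-tris(methoxymethoxy)phenyl]hept-5-yn-1-one
Conditions: CBr4, PPh3, CH2Cl2, −20 → 0 °C
Reagents that add atoms: carbon tetrabromide, BrC(Br)(Br)Br
Why: Appel bromination of the primary propargylic alcohol under neutral conditions that should leave the MOM acetals and the ketone untouched.

Step 9
Reactants: 5 (4R)-11-bromoundeca-6,9-diyn-4-ol; 14 ethynyltrimethylsilane; 13 7-bromo-1-[2,4,6-tris(methoxymethoxy)phenyl]hept-5-yn-1-one
Product: 17 (17R)-17-hydroxy-1-[2,4,6-tris(methoxymethoxy)phenyl]icosa-5,8,11,14-tetrayn-1-one, via silyl-capped triyne 15 (not isolated), via terminal triyne 16 (not isolated)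
Conditions: 14 (1.1 equiv), CuI, NaI, K2CO3, DMF, rt, Ar; then 13 (1.2 equiv), CsF, rt
Reagents that add atoms: none
Why: In the first stage the copper(I) acetylide of 14 displaces the propargylic halide of 5 (iodide formed in situ) at its primary carbon to give 15, in which the trimethylsilyl group blocks the second C–H of acetylene so that the C2 unit is alkylated only once. Fluoride then removes silicon, the freed terminus of 16 is recaptured as a copper acetylide, and this attacks the primary propargylic carbon of 13, forming the bond between the alkyne carbon that becomes C8 and the CH2 that becomes C7 and completing the C20 chain from three components. The closest known reaction type is the copper-mediated carbonate/iodide coupling of terminal alkynes with propargylic halides used for skipped diynes, combined with fluoride unmasking of an alkynylsilane in the same flask. No ring is closed and no stereocentre is created; C17 is remote and its free hydroxyl is not deprotonated by carbonate or fluoride. The step needs single rather than double alkylation of acetylene (secured by the silyl cap and the order of addition), SN2 over SN2′ attack (both electrophilic carbons are unsubstituted primary propargylic CH2 groups and the nucleophile is a soft copper acetylide) and freedom from propargyl-to-allenyl isomerisation (only weak bases at room temperature); the ketone α-CH2 of 13 cannot cyclise onto its own bromide because the alkyne lies in between.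

Step 10
Reactants: 17 (17R)-17-hydroxy-1-[2,4,6-tris(methoxymethoxy)phenyl]icosa-5,8,11,14-tetrayn-1-one
Product: 18 (5Z,8Z,11Z,14Z,17R)-17-hydroxy-1-[2,4,6-tris(methoxymethoxy)phenyl]icosa-5,8,11,14-tetraen-1-one
Conditions: H2 (1 atm), Lindlar catalyst, quinoline, EtOAc, rt; stopped at 4 equiv H2
Reagents that add atoms: none
Why: Lindlar semihydrogenation: syn delivery of H2 on the poisoned palladium surface should turn each of the four internal alkynes into a Z-alkene, quinoline suppressing over-reduction and isomerisation, while the hindered aryl ketone, the MOM acetals and C17 are unaffected.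

Step 11
Reactants: 18 (5Z,8Z,11Z,14Z,17R)-17-hydroxy-1-[2,4,6-tris(methoxymethoxy)phenyl]icosa-5,8,11,14-tetraen-1-one
Product: 19 (5Z,8Z,11Z,14Z,17R)-17-hydroxy-1-(2,4,6-trihydroxyphenyl)icosa-5,8,11,14-tetraen-1-one
Conditions: HCl (3 M in MeOH), 35 °C, Ar, dark
Reagents that add atoms: none
Why: Acid-catalysed acetal methanolysis of the three aryl MOM ethers (formaldehyde is trapped as its dimethyl acetal instead of attacking the electron-rich ring); skipped Z-polyenes and the secondary alcohol should survive methanolic HCl, so neither the alkene geometries nor C17 is disturbed.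

**Compound list**
1 | (R)-2-propyloxirane | CCC[C@@H]1CO1 | starting material
2 | (R)-hept-1-yn-4-ol | CCC[C@@H](O)CC#C | intermediate
3 | 4-chlorobut-2-yn-1-ol | OCC#CCCl | starting material
4 | (8R)-undeca-2,5-diyne-1,8-diol | CCC[C@@H](O)CC#CCC#CCO | intermediate
5 | (4R)-11-bromoundeca-6,9-diyn-4-ol | CCC[C@@H](O)CC#CCC#CCBr | intermediate
6 | phloroglucinol (benzene-1,3,5-triol) | Oc1cc(O)cc(O)c1 | starting material
7 | 1,3,5-tris(methoxymethoxy)benzene | COCOc1cc(OCOC)cc(OCOC)c1 | intermediate
8 | hex-5-ynoic acid | C#CCCCC(=O)O | starting material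
9 | 7-hydroxyhept-5-ynoic acid | OCC#CCCCC(=O)O | intermediate
10 | 7-hydroxy-N-methoxy-N-methylhept-5-ynamide | CON(C)C(=O)CCCC#CCO | intermediate
11 | [2,4,6-tris(methoxymethoxy)phenyl]lithium | [Li]c1c(OCOC)cc(OCOC)cc1OCOC | intermediate
12 | 7-hydroxy-1-[2,4,6-tris(methoxymethoxy)phenyl]hept-5-yn-1-one | O=C(CCCC#CCO)c1c(OCOC)cc(OCOC)cc1OCOC | intermediate
13 | 7-bromo-1-[2,4,6-tris(methoxymethoxy)phenyl]hept-5-yn-1-one | O=C(CCCC#CCBr)c1c(OCOC)cc(OCOC)cc1OCOC | intermediate
14 | ethynyltrimethylsilane | C#C[Si](C)(C)C | starting material
15 | (4R)-13-(trimethylsilyl)trideca-6,9,12-triyn-4-ol | CCC[C@@H](O)CC#CCC#CCC#C[Si](C)(C)C | intermediate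
16 | (4R)-trideca-6,9,12-triyn-4-ol | CCC[C@@H](O)CC#CCC#CCC#C | intermediate
17 | (17R)-17-hydroxy-1-[2,4,6-tris(methoxymethoxy)phenyl]icosa-5,8,11,14-tetrayn-1-one | CCC[C@@H](O)CC#CCC#CCC#CCC#CCCCC(=O)c1c(OCOC)cc(OCOC)cc1OCOC | intermediate
18 | (5Z,8Z,11Z,14Z,17R)-17-hydroxy-1-[2,4,6-tris(methoxymethoxy)phenyl]icosa-5,8,11,14-tetraen-1-one | CCC[C@@H](O)C/C=C\C/C=C\C/C=C\C/C=C\CCCC(=O)c1c(OCOC)cc(OCOC)cc1OCOC | intermediate
19 | (5Z,8Z,11Z,14Z,17R)-17-hydroxy-1-(2,4,6-trihydroxyphenyl)icosa-5,8,11,14-tetraen-1-one | CCC[C@@H](O)C/C=C\C/C=C\C/C=C\C/C=C\CCCC(=O)c1c(O)cc(O)cc1O | target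

**Totals**
Total step count: 11. Longest linear sequence: 7 steps (steps 5, 6, 7, 8, 9, 10, 11, from hex-5-ynoic acid).

**Steps most likely to fail**

Step 9. The silyl cap may be lost prematurely in the first stage, which would let the C2 unit be alkylated twice by 5. Once unmasked, the skipped triyne may also undergo base-induced propargyl-to-allenyl isomerisation before it is intercepted. The fallback gives up the one-flask format and sets out from 5. Coupling with (triisopropylsilyl)acetylene under CuI/NaI/Cs2CO3 in DMF should give the carbonate-stable (4R)-13-(triisopropylsilyl)trideca-6,9,12-triyn-4-ol F1, which is isolated and purified. Buffered desilylation (TBAF/AcOH, THF, −20 °C) releases 16, which is used at once in a separate, standard CuI/NaI/Cs2CO3 coupling with 13. The route is rejoined at 17.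

Step 10. Some of the four triple bonds may be over-reduced while others stay incompletely reduced, and partial Z-to-E isomerisation would give mixtures that are hard to separate. The fallback spreads the reduction over smaller molecules and sets out from 4. Lindlar semihydrogenation of the diynediol should give (2Z,5Z,8R)-undeca-2,5-diene-1,8-diol F2, and selective Appel bromination of its primary allylic hydroxyl gives (4R,6Z,9Z)-11-bromoundeca-6,9-dien-4-ol F3. The same copper-mediated linchpin coupling with 14 and then 13 passes through (4R,6Z,9Z)-13-(trimethylsilyl)trideca-6,9-dien-12-yn-4-ol F4 and (4R,6Z,9Z)-trideca-6,9-dien-12-yn-4-ol F5 to (11Z,14Z,17R)-17-hydroxy-1-[2,4,6-tris(methoxymethoxy)phenyl]icosa-11,14-diene-5,8-diyn-1-one F6. Only two triple bonds then remain for the final Lindlar reduction, which comes back to the route at 18.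

Step 3. Chemoselectivity between the primary propargylic and the secondary hydroxyl may be lost, leading to double bromination or substitution with inversion at C17. The fallback avoids hydroxyl activation altogether and sets out from 2. Double deprotonation (EtMgBr, 2.1 equiv, THF) and CuCl-catalysed coupling of the alkynyl Grignard with excess 1,4-dichlorobut-2-yne should give (4R)-11-chloroundeca-6,9-diyn-4-ol F7 directly. F7 takes the place of 5 in step 9 (NaI activates the chloride in situ) and the route is rejoined at 15.

**Further compounds**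
F1 | step 9 | (4R)-13-(triisopropylsilyl)trideca-6,9,12-triyn-4-ol | CCC[C@@H](O)CC#CCC#CCC#C[Si](C(C)C)(C(C)C)C(C)C
F2 | step 10 | (2Z,5Z,8R)-undeca-2,5-diene-1,8-diol | CCC[C@@H](O)C/C=C\C/C=C\CO
F3 | step 10 | (4R,6Z,9Z)-11-bromoundeca-6,9-dien-4-ol | CCC[C@@H](O)C/C=C\C/C=C\CBr
F4 | step 10 | (4R,6Z,9Z)-13-(trimethylsilyl)trideca-6,9-dien-12-yn-4-ol | CCC[C@@H](O)C/C=C\C/C=C\CC#C[Si](C)(C)C
F5 | step 10 | (4R,6Z,9Z)-trideca-6,9-dien-12-yn-4-ol | CCC[C@@H](O)C/C=C\C/C=C\CC#C
F6 | step 10 | (11Z,14Z,17R)-17-hydroxy-1-[2,4,6-tris(methoxymethoxy)phenyl]icosa-11,14-diene-5,8-diyn-1-one | CCC[C@@H](O)C/C=C\C/C=C\CC#CCC#CCCCC(=O)c1c(OCOC)cc(OCOC)cc1OCOC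
F7 | step 3 | (4R)-11-chloroundeca-6,9-diyn-4-ol | CCC[C@@H](O)CC#CCC#CCCl
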